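## Analysis of the target

Compound 15 is a 1,4-naphthoquinone: quinone ring A (C1–C4 with C4a and C8a) carries a methoxy group on C2 and a hydrogen on C3, and benzenoid ring B (C4a, C5–C8, C8a) carries a methoxy group on C6 and a 3,4-dimethoxyphenyl ring (primed numbering) on C8. There is no stereocentre, and because the primed ring has no ortho substituent the C8–C1' axis should rotate freely, so the molecule is achiral and the whole problem is one of regiochemistry. The sensitive function is the 2-methoxyquinone, a vinylogous ester that exchanges its methoxy group with nucleophiles, is attacked by strong bases and is easily reduced; the electron-rich aryl rings would in turn suffer under strong oxidants. Two relationships make the synthesis hard: the C2 methoxy group must lie on the side of the C1 carbonyl, the one peri to the aryl group, and the C6 methoxy group is meta to both C8 and C4a, a pattern that electrophilic substitution does not deliver. In addition, C4a, C8a and C8 are three neighbouring ring carbons that each hold a carbon substituent, and the groups on C8 and C8a (the aryl ring and C1) press on each other across the peri gap, so bonds to these positions are slow to form on a preformed biaryl. The strategy rests on C8a being the middle carbon of this 1,2,3-trisubstituted arrangement: an aryne spanning C8 and C8a can take a carbon nucleophile at C8 and a carbon electrophile at C8a in one operation, while a halogen kept on C4a directs the addition and later serves as the handle for C4. Ring A can then be closed by carbonyl condensation at its final oxidation level, so no oxidation is needed in the presence of the electron-rich rings.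

## Retrosynthetic reasoning

**O2–methyl bond.** The methyl ether at C2 is removed first, which leads back to the hydroxyquinone 14. The 2-methoxyquinone is the most nucleophile-sensitive group of 15, whereas 14 is its stable, acidic parent. Leaving the methyl group to the end allows ring A to be closed under basic conditions that the ether would not survive. The forward reaction has to place the methyl group on the C2 oxygen and not on the C4 oxygen, which is a matter of thermodynamic control in favour of the para-quinone.

**C2–C3 bond.** Ring A of 14 is opened between C2 and C3 to give the acetyl keto ester 13. In 13, C3 is the methyl carbon of a ketone (the only enolisable position) and C2 is an ester carbon, so the ring closes by a Claisen condensation. That condensation delivers C1, C2 and C4 directly at the quinone oxidation level. A cut at C3–C4 or C4–C4a would call for a radical or pericyclic closure followed by an oxidation. The forward reaction must make the enolate choose the ester carbon C2 (six-membered ring) over the ketone carbon C1 (five-membered ring); only the former ends in a stabilised anion.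

**C4–C4a bond.** The acetyl group of 13 is detached at C4–C4a, which gives the aryl chloride 10 and the acetyl anion equivalent 11. Chlorine is wanted at C4a because it does two jobs: it is the coupling handle for C4, and one stage earlier it is the substituent that steers the aryne addition. The forward reaction has to couple an aryl chloride with one ortho substituent without harming the keto ester.

**C8–C1' and C1–C8a bonds (key disconnection).** Compound 10 is cut at two bonds on adjacent ring carbons at once, the biaryl bond and the bond from C8a to the keto carbon. This leaves the aryne 8 (triple bond between C8 and C8a, chlorine on C4a), the aryl nucleophile 5 and the electrophile 6. Made one at a time, each of these bonds would have to be formed at a doubly ortho-substituted position. On the aryne both form in one flask: 5 adds at C8, and the carbon–magnesium bond that appears at C8a in 9 is acylated by 6. The aryne 8 comes from the Grignard reagent 7 and hence from the iodide 3. The forward reaction needs loss of bromide only, addition at C8 only, and a single acylation.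

**C–I bond and C–Mg bond.** The iodide 3 comes from the commercial dihaloanisole 1 by metalation between the two halogens (aryllithium 2) and iodination. The Grignard reagent 5 comes from the commercial bromide 4. Each is one reliable step, so the risk of the route sits in the three-component step.

## Alternatives that were turned down

**Alternative 1:** Ring B would be built onto an arene that already has the oxygen pattern of ring A.
- Disconnection: the C8–C8a bond, leading to the open-chain 1-(3,4-dimethoxyphenyl)-4-(2,4,5-trimethoxyphenyl)butane-1,3-dione A1.
- Forward key step: strong acid would make the free ortho carbon of the trimethoxyphenyl ring (the future C8a) attack the aryl ketone. Dehydration and enolisation would give 4-(3,4-dimethoxyphenyl)-5,6,8-trimethoxynaphthalen-2-ol A2. O-methylation and oxidative demethylation of the para-dimethoxy pair with (NH4)2Ce(NO3)6 would then lead to 15.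
- For it: the chemistry is classical and free of tin and palladium. The C2 methoxy group is in place from the start, so there is no question of which quinone oxygen is methylated; on that point it is stronger than the chosen route.
- Against it: the electrophile is a ketone conjugated to an electron-rich ring and tied up in an enolised 1,3-diketone. The attacking carbon is activated by only one ortho methoxy group. The ring closure itself must force the aryl group into the peri position beside a methoxy group. The final oxidation must pick one ring out of a molecule with five methoxy groups and a veratrole unit.
- Comparison: the step count is similar once the preparation of A1 is included. The chosen strategy instead makes the crowded C8–aryl bond on an aryne, which is not sensitive to steric or electronic deactivation, and reaches the quinone level without an oxidant.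

**Alternative 2:** Ring A would be closed by a radical.
- Disconnection: the C3–C4 bond, leading to 3-(3,4-dimethoxyphenyl)-5-methoxy-2-(2-methoxyprop-2-enoyl)benzaldehyde A3.
- Forward key step: photoexcited (Bu4N)4W10O32 would abstract the formyl hydrogen. The aroyl radical would add in a 6-endo fashion to the terminal alkene carbon, giving a radical at C2 stabilised by both the methoxy and the carbonyl group. Back-transfer of hydrogen would give racemic 8-(3,4-dimethoxyphenyl)-2,6-dimethoxy-2,3-dihydronaphthalene-1,4-dione A4, which would need dehydrogenation to 15.
- For it: the closure is catalytic and redox-neutral, runs under neutral conditions, and carries the C2 methoxy group in with certainty, so it also avoids the final methylation question.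
- Against it: A3 contains the same crowded 1,2,3-triad as the target, now with an aldehyde and a polymerisable enone, so the hardest part of the problem is only moved into the precursor. Hydrogen abstraction could also occur at the methoxy C–H bonds. In A4 the methoxy group is β to the C4 carbonyl, so enolisation can expel methanol and give the quinone without the C2 substituent. A stereocentre is made only to be erased, and an extra oxidation is needed.
- Comparison: the chosen strategy is shorter and carries ring A in as a robust ester and acetyl group.

**Alternative 3:** Ring A would come from a four-membered ring.
- Disconnection: the C4–C4a bond, leading to racemic 4-[2-(3,4-dimethoxyphenyl)-4-methoxyphenyl]-4-hydroxy-3-methoxycyclobut-2-en-1-one A5.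
- Forward key step: heating would open A5 in a conrotatory way, with the hydroxyl group turning outward, to an aryl vinylketene. Six-electron closure onto the free ortho carbon and tautomerisation would give 8-(3,4-dimethoxyphenyl)-2,6-dimethoxynaphthalene-1,4-diol A6. A mild oxidation would complete 15.
- For it: this is a robust and well-tested way to make highly substituted quinones. It fixes methoxy at C2 and hydrogen at C3 without ambiguity, and its last oxidation is gentle. On regiochemical certainty in ring A it is stronger than the chosen route.
- Against it: A5 needs a lithiated biaryl to add, with the correct choice of carbonyl, to a four-membered-ring dione, and the carbanion carbon is flanked by the aryl group. Both partners take about two steps each, the dione from a costly precursor, and the biaryl bond still has to be made separately by a selective cross-coupling.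
- Comparison: the chosen strategy makes the biaryl bond and the C1–C8a bond together from simple haloarenes and is about one step shorter. In return it accepts the O-methylation question of step 6, which this alternative does not have.

Key step: step 3

## Route

Step 1
Reactants: 1 1-bromo-3-chloro-5-methoxybenzene
Product: 3 1-bromo-3-chloro-2-iodo-5-methoxybenzene, via aryllithium 2 (not isolated)
Conditions: LiN(iPr)2 (1.1 equiv), THF, −78 °C; then I2, THF, −78 °C → rt
Reagents that add atoms: iodine, II
Why: Directed deprotonation followed by iodinolysis; the hydrogen between the two halogens is the most acidic on the ring, so the amide base should remove it in preference to those next to the methoxy group, and at −78 °C the 2,6-dihaloaryllithium 2 should neither lose lithium halide nor let a halogen migrate before iodine captures it. The same operation on 1,3-dihalobenzenes is the usual way to 2,6-dihaloiodobenzenes.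

Step 2
Reactants: 4 4-bromo-1,2-dimethoxybenzene
Product: 5 3,4-dimethoxyphenylmagnesium bromide (THF solution, titrated and used directly)
Conditions: Mg turnings, I2 (cat.), THF, 40–50 °C
Reagents that add atoms: magnesium, [Mg]
Why: Grignard formation by insertion of magnesium into the aryl–bromine bond; the electron-rich bromide should insert smoothly in THF once the metal surface is activated.

Step 3
Reactants: 3 1-bromo-3-chloro-2-iodo-5-methoxybenzene, 5 3,4-dimethoxyphenylmagnesium bromide, 6 dimethyl oxalate
Product: 10 methyl 2-[2-chloro-6-(3,4-dimethoxyphenyl)-4-methoxyphenyl]-2-oxoacetate, via aryl Grignard reagent 7 (not isolated), via 3-chloro-5-methoxybenzyne 8 (not isolated), via biaryl Grignard reagent 9 (not isolated)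
Conditions: iPrMgCl·LiCl (1.0 equiv), THF, −40 °C; 5 (1.3 equiv), −40 → 25 °C; then cannulated into 6 (4 equiv), THF, −40 → 0 °C; aq. NH4Cl
Reagents that add atoms: none
Why: Iodine–magnesium exchange on 3 is fast at −40 °C and selective for iodine, and should give 7 with magnesium on the carbon between bromine and chlorine. On warming, 7 should undergo β-elimination of MgBrCl, bromide being the better leaving group, to give the aryne 8 across the carbons that become C8 and C8a. The aryl Grignard reagent 5 should add to 8 at the carbon remote from chlorine, because the inductively withdrawing C–Cl bond distorts the aryne so that the developing carbanion sits beside chlorine and the incoming aryl group stays away from it; the methoxy group, meta to the attacked carbon, has only a weak and opposing influence. The biaryl Grignard reagent 9 should keep its ortho chlorine at or below room temperature, since loss of chloride needs clearly more heat than loss of bromide, and on transfer into excess 6 it displaces one methoxide to give the α-keto ester 10. The closest known reaction type is the one-pot arylmagnesiation of 3-haloarynes generated from 2,6-dihaloiodobenzenes, as used for m-terphenyls, stopped here after the first aryne cycle and joined to the standard acylation of aryl Grignard reagents by dialkyl oxalates. No ring is closed and no stereocentre is formed. The step needs one aryne only (secured by the bromine/chlorine difference and the temperature ceiling), addition at C8 (secured by the chlorine next to the aryne) and a single acylation (secured by inverse addition to excess 6 at low temperature and by the two ortho substituents of 9, which shield the new ketone).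

Step 4
Reactants: 10 methyl 2-[2-chloro-6-(3,4-dimethoxyphenyl)-4-methoxyphenyl]-2-oxoacetate, 11 tributyl(1-ethoxyvinyl)stannane
Product: 13 methyl 2-[2-acetyl-6-(3,4-dimethoxyphenyl)-4-methoxyphenyl]-2-oxoacetate, via enol ether 12 (not isolated)
Conditions: Pd2(dba)3 (2 mol %), P(tBu)3 (8 mol %), CsF (2.2 equiv), dioxane, 100 °C; then 1 M HCl, THF, rt
Reagents that add atoms: water, O
Why: Stille coupling of an aryl chloride with zerovalent palladium carrying the bulky, electron-rich P(tBu)3 and with fluoride activation of tin, conditions developed for aryl chlorides; oxidative addition is helped by the ortho keto group. The 1-ethoxyvinyl group is an acetyl anion equivalent, and dilute acid should hydrolyse the enol ether 12 to the methyl ketone without touching the keto ester or the aryl ethers.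

Step 5
Reactants: 13 methyl 2-[2-acetyl-6-(3,4-dimethoxyphenyl)-4-methoxyphenyl]-2-oxoacetate
Product: 14 8-(3,4-dimethoxyphenyl)-2-hydroxy-6-methoxynaphthalene-1,4-dione
Conditions: NaOMe (2.5 equiv), MeOH, 0 °C → rt; then 1 M HCl
Reagents that add atoms: none
Why: Intramolecular Claisen (Dieckmann-type) condensation: the acetyl methyl group is the only enolisable position, its enolate attacks the ester carbon C2 in a 6-exo-trig closure, and loss of methoxide leaves ring A at the quinone oxidation level as the stable vinylogous carboxylate of 14, which drives the equilibrium. Aldol addition of the same enolate to the C1 ketone (five-membered ring) is reversible under methoxide and should drain into 14, which is released on acidification.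

Step 6
Reactants: 14 8-(3,4-dimethoxyphenyl)-2-hydroxy-6-methoxynaphthalene-1,4-dione
Product: 15 8-(3,4-dimethoxyphenyl)-2,6-dimethoxynaphthalene-1,4-dione
Conditions: conc. HCl (cat.), MeOH, reflux
Reagents that add atoms: methanol, CO
Why: Acid-catalysed etherification of a vinylogous carboxylic acid (Fischer-type): methanol adds at C2 of protonated 14 and water is lost. The reaction is reversible and under thermodynamic control, so the 2-methoxy-1,4-quinone should prevail over the isomeric 4-methoxy-1,2-quinone; this is the standard conversion of 2-hydroxy-1,4-naphthoquinones into their methyl ethers.

## Compound list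

1 | 1-bromo-3-chloro-5-methoxybenzene | COc1cc(Cl)cc(Br)c1 | starting material
2 | (2-bromo-6-chloro-4-methoxyphenyl)lithium | COc1cc(Cl)c([Li])c(Br)c1 | intermediate
3 | 1-bromo-3-chloro-2-iodo-5-methoxybenzene | COc1cc(Cl)c(I)c(Br)c1 | intermediate
4 | 4-bromo-1,2-dimethoxybenzene | COc1ccc(Br)cc1OC | starting material
5 | 3,4-dimethoxyphenylmagnesium bromide | COc1ccc([Mg]Br)cc1OC | intermediate
6 | dimethyl oxalate | COC(=O)C(=O)OC | starting material
7 | 2-bromo-6-chloro-4-methoxyphenylmagnesium chloride | COc1cc(Cl)c([Mg]Cl)c(Br)c1 | intermediate
8 | 3-chloro-5-methoxybenzyne (3-chloro-5-methoxy-1,2-didehydrobenzene) | COC1=CC#CC(Cl)=C1 | intermediate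
9 | 2-chloro-6-(3,4-dimethoxyphenyl)-4-methoxyphenylmagnesium bromide | COc1cc(Cl)c([Mg]Br)c(-c2ccc(OC)c(OC)c2)c1 | intermediate
10 | methyl 2-[2-chloro-6-(3,4-dimethoxyphenyl)-4-methoxyphenyl]-2-oxoacetate | COC(=O)C(=O)c1c(Cl)cc(OC)cc1-c1ccc(OC)c(OC)c1 | intermediate
11 | tributyl(1-ethoxyvinyl)stannane | CCCC[Sn](CCCC)(CCCC)C(=C)OCC | starting material
12 | methyl 2-[2-(3,4-dimethoxyphenyl)-6-(1-ethoxyvinyl)-4-methoxyphenyl]-2-oxoacetate | CCOC(=C)c1cc(OC)cc(-c2ccc(OC)c(OC)c2)c1C(=O)C(=O)OC | intermediate
13 | methyl 2-[2-acetyl-6-(3,4-dimethoxyphenyl)-4-methoxyphenyl]-2-oxoacetate | COC(=O)C(=O)c1c(C(C)=O)cc(OC)cc1-c1ccc(OC)c(OC)c1 | intermediate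
14 | 8-(3,4-dimethoxyphenyl)-2-hydroxy-6-methoxynaphthalene-1,4-dione | OC1=CC(=O)c2cc(OC)cc(-c3ccc(OC)c(OC)c3)c2C1=O | intermediate
15 | 8-(3,4-dimethoxyphenyl)-2,6-dimethoxynaphthalene-1,4-dione | COC1=CC(=O)c2cc(OC)cc(-c3ccc(OC)c(OC)c3)c2C1=O | target

## Step count and least certain steps

Total step count: 6. Longest linear sequence: 5 steps (steps 1, 3, 4, 5 and 6); step 2 is the side branch.

**Step 3 (key step).** The two eliminations may fall out of step. Bromide loss from 7 may be too slow at a temperature where 9 is still intact, so that 7 is acylated before it has formed the aryne. Or 9 may lose chloride, form a second aryne and take up a second aryl group. The selectivity rests only on the leaving-group difference between bromide and chloride in two Grignard reagents that also differ in their other ortho substituent, so the temperature window may be narrow. Fallback: setting out from 3, the exchange with iPrMgCl·LiCl is run at −40 °C and the cold solution of 7 is acylated at once with 6, without warming, to give methyl 2-(2-bromo-6-chloro-4-methoxyphenyl)-2-oxoacetate F1. A Suzuki–Miyaura coupling of F1 with 3,4-dimethoxyphenylboronic acid (Pd(PPh3)4, anhydrous K3PO4, toluene, 90 °C), in which zerovalent palladium inserts into the C–Br bond well before the C–Cl bond, comes back to the route at 10.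

**Step 5.** The enolate may add to the C1 ketone, which is much more electrophilic than the ester, and the five-membered aldol adduct may dehydrate or decay instead of reverting; the peri aryl group also resists the flattening of C1 into the new ring. Fallback: setting out from 12, which would be isolated by leaving out the acid treatment of step 4, NaBH4 (MeOH, −20 °C) reduces the only ketone present and gives racemic methyl 2-[2-(3,4-dimethoxyphenyl)-6-(1-ethoxyvinyl)-4-methoxyphenyl]-2-hydroxyacetate F2. Dilute HCl in THF unmasks the acetyl group to give racemic methyl 2-[2-acetyl-6-(3,4-dimethoxyphenyl)-4-methoxyphenyl]-2-hydroxyacetate F3. With C1 at the alcohol level no aldol pathway exists, so NaOMe in MeOH closes the ring onto the ester, and enolisation gives 8-(3,4-dimethoxyphenyl)-6-methoxynaphthalene-1,2,4-triol F4. Air oxidises F4 during work-up, and the route is rejoined at 14.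

**Step 4.** Oxidative addition into the C–Cl bond or transmetalation from tin may be slow beside the bulky keto ester, and the keto ester may be degraded by fluoride during long heating at 100 °C. Fallback: setting out from 10, a Suzuki–Miyaura coupling with vinylboronic acid pinacol ester (Pd(OAc)2, SPhos, K3PO4, toluene, 90 °C) gives methyl 2-[2-(3,4-dimethoxyphenyl)-6-ethenyl-4-methoxyphenyl]-2-oxoacetate F5. A Tsuji–Wacker oxidation (PdCl2, CuCl, O2, DMF–H2O, rt) converts the styrene into the methyl ketone and comes back to the route at 13. This replaces the tin reagent and the hydrolytic unmasking by a boron reagent and an oxidative one.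

**Step 1.** Deprotonation may occur next to the methoxy group instead of between the halogens, or 2 may lose lithium bromide or let a halogen migrate if the temperature rises. Fallback: setting out from 1, electrophilic iodination (N-iodosuccinimide, CF3CO2H, MeCN, rt) is steered by the methoxy group to its para position, which is the same carbon, and gives 3 directly after separation from ortho isomers; this fallback makes no new compound (F0).

**Step 6.** Methylation may occur on the C4 oxygen, giving the ortho-quinone ether, or the reversible etherification may stop short of completion. Fallback: setting out from 14, SOCl2 (reflux) converts the vinylogous acid into its chloride, 2-chloro-8-(3,4-dimethoxyphenyl)-6-methoxynaphthalene-1,4-dione F6. NaOMe in MeOH at 0 °C then replaces chloride at C2 by addition–elimination and arrives at 15.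

## Further compounds

F1 | step 3 | methyl 2-(2-bromo-6-chloro-4-methoxyphenyl)-2-oxoacetate | COC(=O)C(=O)c1c(Cl)cc(OC)cc1Br
F2 | step 5 | methyl 2-[2-(3,4-dimethoxyphenyl)-6-(1-ethoxyvinyl)-4-methoxyphenyl]-2-hydroxyacetate (racemic) | CCOC(=C)c1cc(OC)cc(-c2ccc(OC)c(OC)c2)c1C(O)C(=O)OC
F3 | step 5 | methyl 2-[2-acetyl-6-(3,4-dimethoxyphenyl)-4-methoxyphenyl]-2-hydroxyacetate (racemic) | COC(=O)C(O)c1c(C(C)=O)cc(OC)cc1-c1ccc(OC)c(OC)c1
F4 | step 5 | 8-(3,4-dimethoxyphenyl)-6-methoxynaphthalene-1,2,4-triol | Oc1cc(O)c2cc(OC)cc(-c3ccc(OC)c(OC)c3)c2c1O
F5 | step 4 | methyl 2-[2-(3,4-dimethoxyphenyl)-6-ethenyl-4-methoxyphenyl]-2-oxoacetate | COC(=O)C(=O)c1c(C=C)cc(OC)cc1-c1ccc(OC)c(OC)c1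
F0 | step 1 | none | none
F6 | step 6 | 2-chloro-8-(3,4-dimethoxyphenyl)-6-methoxynaphthalene-1,4-dione | ClC1=CC(=O)c2cc(OC)cc(-c3ccc(OC)c(OC)c3)c2C1=O
A1 | alternative 1 | 1-(3,4-dimethoxyphenyl)-4-(2,4,5-trimethoxyphenyl)butane-1,3-dione | COc1ccc(cc1OC)C(=O)CC(=O)Cc1cc(OC)c(OC)cc1OC
A2 | alternative 1 | 4-(3,4-dimethoxyphenyl)-5,6,8-trimethoxynaphthalen-2-ol | COc1cc(OC)c2cc(O)cc(-c3ccc(OC)c(OC)c3)c2c1OC
A3 | alternative 2 | 3-(3,4-dimethoxyphenyl)-5-methoxy-2-(2-methoxyprop-2-enoyl)benzaldehyde | COC(=C)C(=O)c1c(C=O)cc(OC)cc1-c1ccc(OC)c(OC)c1
A4 | alternative 2 | 8-(3,4-dimethoxyphenyl)-2,6-dimethoxy-2,3-dihydronaphthalene-1,4-dione (racemic) | COC1CC(=O)c2cc(OC)cc(-c3ccc(OC)c(OC)c3)c2C1=O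
A5 | alternative 3 | 4-[2-(3,4-dimethoxyphenyl)-4-methoxyphenyl]-4-hydroxy-3-methoxycyclobut-2-en-1-one (racemic) | COC1=CC(=O)C1(O)c1ccc(OC)cc1-c1ccc(OC)c(OC)c1
A6 | alternative 3 | 8-(3,4-dimethoxyphenyl)-2,6-dimethoxynaphthalene-1,4-diol | COc1cc(O)c2cc(OC)cc(-c3ccc(OC)c(OC)c3)c2c1O
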